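**Retrosynthetic overview**
- The butenolide ring is made last, from a C-12 aldehyde by Wittig olefination with a lactone ylide and double-bond migration. The C-17 carboxyl and the C-9 side chain both come from a C-9 ketone (β-keto ester, enol triflate, Negishi coupling, dissolving-metal reduction).
- Ring A (C-1, C-2, C-3, C-4, C-5, C-10) is closed onto ring B in one anionic cascade: a ring-B enolate, phenyl vinyl sulfone (C-1/C-2) and MeI form C-10–C-1, C-2–C-3 and C-4–C-18.
- Enabling feature: C-4 carries the C-19 carboxyl, so C-3=C-4 can be an acrylate acceptor whose enolate is then methylated on the face away from the axial C-20 methyl. C-10 sits α to a C-9 carbonyl (the later side-chain carbon), so it is a regiodefined enolate. The sulfone makes C-1/C-2 a traceless two-carbon linchpin.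
- Ring B is bought as (R)-carvone (C-9 ketone, C-10 methyl, C-5 acceptor carbon). Its stereocentre (C-7, isopropenyl) sets C-5, is relayed to C-10, C-4, C-9 and C-8, and is then removed by dealkenylation.
- Order of ring formation: ring B (bought), ring A (key step), butenolide ring (last).

Key step: step 5

Remark: labdane numbering is used for every compound (C-17 on C-8; C-18 α and C-19 β on C-4; C-20 on C-10; side chain C-11 to C-16; α/β refer to the usual drawing with C-20 β). Conjugate addition to carvone is assumed to occur anti to the isopropenyl group, as is usual for 5-substituted cyclohexenones, and compounds 2, 7, 16, 21 and TASF are taken as commercial.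

Step 1
Reactants: 1 (R)-(−)-carvone; 2 tert-butyl methyl malonate
Product: 3 tert-butyl methyl 2-[2-methyl-3-oxo-5-(prop-1-en-2-yl)cyclohexyl]malonate (malonyl group at C-5 β, trans to the 7α-isopropenyl group; epimers at C-10 and at the malonate carbon)
Conditions: NaOMe (0.2 equiv), MeOH, 0 °C to rt
Reagents that add atoms: none
Why: Base-catalysed Michael addition to the enone, in which axial attack on C-5 anti to the pseudo-equatorial isopropenyl group should set C-5 under kinetic control (the C-10 and malonate centres are epimerisable and are erased later).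

Step 2
Reactants: 3 Michael adduct
Product: 4 malonic half-ester, 3-tert-butoxy-3-oxo-2-[2-methyl-3-oxo-5-(prop-1-en-2-yl)cyclohexyl]propanoic acid (ring configuration as in 3)
Conditions: LiOH·H2O (1.05 equiv), THF/H2O, 0 °C; then 1 M HCl
Reagents that add atoms: lithium hydroxide, [Li+].[OH-]
Why: Chemoselective saponification, in which hydroxide should cleave the unhindered methyl ester of the mixed malonate while the tert-butyl ester, the ketone and C-5 stay untouched.

Step 3
Reactants: 4 malonic half-ester
Product: 5 tert-butyl 2-[2-methyl-3-oxo-5-(prop-1-en-2-yl)cyclohexyl]prop-2-enoate (5β-acrylate unit; 7α-isopropenyl; C-10 epimers)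
Conditions: (CH2O)n, Et2NH, EtOAc, reflux
Reagents that add atoms: formaldehyde (from paraformaldehyde), C=O
Why: Decarboxylative Mannich methylenation of a malonic half-ester (aminomethylation, then loss of CO2 and amine) should give the 2-substituted acrylate, that is C-3=C-4 bearing C-19, without touching a stereocentre.

Step 4
Reactants: 5 acrylate ketone
Product: 6 tert-butyl 2-[2-methyl-5-(prop-1-en-2-yl)-3-(trimethylsilyloxy)cyclohex-2-en-1-yl]prop-2-enoate (C-9/C-10 silyl enol ether)
Conditions: Me3SiCl, NaI, Et3N, MeCN, rt; non-aqueous work-up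
Reagents that add atoms: chlorotrimethylsilane, C[Si](C)(C)Cl
Why: Equilibrating silylation with Me3SiI made in the flask should favour the more substituted enol ether, which fixes the site of later enolate formation at C-10 and removes the C-10 epimer question.

Step 5
Reactants: 6 silyl enol ether; 7 phenyl vinyl sulfone
Product: 11 tert-butyl 4α,10β-dimethyl-9-oxo-2-(phenylsulfonyl)-7α-(prop-1-en-2-yl)-5α-decalin-4β-carboxylate (C-2 epimers), via enolate 8 (not isolated), via sulfonyl carbanion 9 (not isolated), via ester enolate 10 (not isolated)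
Conditions: 6 + 7 (1.05 equiv), THF, −78 °C; (Me2N)3S+ Me3SiF2− (TASF, 1.05 equiv), −78 to −40 °C; then MeI (3 equiv), −78 to 0 °C
Reagents that add atoms: iodomethane, CI
Why: Fluoride removes the silyl group from 6 to give the regiodefined C-9/C-10 enolate 8, which adds to the vinyl sulfone (Michael addition, forming C-10–C-1) to give the α-sulfonyl carbanion 9; this closes ring A by a 6-endo-trig Michael addition onto the tethered acrylate (forming C-2–C-3), and the resulting tert-butyl ester enolate 10 is C-methylated in the same flask (C-18). The closest known reaction type is the tandem Michael–Michael–alkylation annulation of ketone enolates (anionic double Michael, Michael-initiated ring closure), here with a vinyl sulfone as a traceless two-carbon linchpin. C-10: the acceptor should add anti to the C-5 substituent, which A(1,2) strain with the C-10 methyl holds pseudo-axial while the C-7 isopropenyl group stays equatorial, and this trans relationship becomes the trans ring fusion (5α-H, 10β-methyl). C-4: the exocyclic ester enolate of the chair ring A should be methylated on the α face, because the β face is shielded by the axial C-10 methyl group (1,3-diaxial), which leaves the ester axial (β) and the new methyl equatorial (α); C-2 forms as a mixture and is erased in step 10. The step needs C-10 over C-8 regiochemistry, which the enol silane and the aprotic low-temperature conditions secure (C-10 cannot reach C-3 itself and O-addition of the enolate to the acrylate is reversible), and 1,4- over 1,2-attack of 9 on the acrylate, which the bulky tert-butyl ester secures.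

Step 6
Reactants: 11 isopropenyl decalone
Product: 13 tert-butyl 4α,10β-dimethyl-9-oxo-2-(phenylsulfonyl)-5α-decalin-4β-carboxylate (C-2 epimers), via methoxy hydroperoxide 12 (not isolated)
Conditions: O3, MeOH, −78 °C; then FeSO4·7H2O (1.2 equiv), PhSH (1.5 equiv), −78 °C to rt
Reagents that add atoms: none
Why: Dealkenylative hydrogenation, in which ozonolysis in methanol gives the α-methoxy hydroperoxide, divalent iron cleaves its O–O bond, the alkoxy radical loses methyl acetate by β-scission and the secondary C-7 radical takes a hydrogen atom from thiophenol, so the carvone stereocentre disappears after it has done its work.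

Step 7
Reactants: 13 decalone
Product: 14 di-tert-butyl 4α,10β-dimethyl-9-oxo-2-(phenylsulfonyl)-5α-decalin-4β,8-dicarboxylate (β-keto ester; keto and enol forms)
Conditions: LiN(SiMe3)2 (2.2 equiv), THF, −78 °C; Boc2O (1.2 equiv), −78 to 0 °C; aq. NH4Cl
Reagents that add atoms: di-tert-butyl dicarbonate, CC(C)(C)OC(=O)OC(=O)OC(C)(C)C
Why: C-10 is quaternary, so only C-8 can be enolised, and Claisen-type C-acylation of the lithium enolate should install C-17 as a tert-butyl ester, the second equivalent of base holding the β-keto ester as its enolate.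

Step 8
Reactants: 14 β-keto ester
Product: 15 enol triflate (C-8=C-9 double bond; triflyloxy group on C-9; C-8 tert-butyl ester)
Conditions: NaH, THF, 0 °C; PhNTf2, rt; aq. NH4Cl
Reagents that add atoms: N-phenylbis(trifluoromethanesulfonimide), O=S(=O)(N(c1ccccc1)S(=O)(=O)C(F)(F)F)C(F)(F)F
Why: O-sulfonylation of the sodium enolate of the β-keto ester should give the β-triflyloxy enoate, which fixes the double bond between C-8 and C-9.

Step 9
Reactants: 15 enol triflate; 16 (1,3-dioxolan-2-ylmethyl)zinc bromide
Product: 17 di-tert-butyl 9-(1,3-dioxolan-2-ylmethyl)-4α,10β-dimethyl-2-(phenylsulfonyl)-5α-decal-8-ene-4β,8-dicarboxylate (tetrasubstituted C-8=C-9 enoate)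
Conditions: Pd(OAc)2 (5 mol %), SPhos (10 mol %), THF, 50 °C
Reagents that add atoms: none
Why: Negishi cross-coupling of the electron-poor enol triflate with a primary alkylzinc reagent should attach C-11 and C-12 (C-12 masked as an acetal) to C-9, the bulky biarylphosphine favouring reductive elimination at the hindered carbon.

Step 10
Reactants: 17 enoate
Product: 19 di-tert-butyl 9β-(1,3-dioxolan-2-ylmethyl)-4α,10β-dimethyl-5α,9α-decalin-4β,8α-dicarboxylate, via kinetic C-8 epimer mixture 18 (not isolated)
Conditions: Li, NH3(l)/THF, tBuOH (2 equiv), −78 °C; NH4Cl; then KOtBu (0.3 equiv), tBuOH/THF, 40 °C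
Reagents that add atoms: none
Why: Dissolving-metal conjugate reduction of the tetrasubstituted enoate with simultaneous reductive cleavage of the C-2 sulfone, in which C-9 should be protonated axially on the α face (anti to the axial C-10 methyl, stereoelectronic control as in enone reductions) so that the side chain is equatorial (β), and base equilibration then moves the C-8 ester to the equatorial α position, trans to the side chain.

Step 11
Reactants: 19 acetal diester
Product: 20 di-tert-butyl 4α,10β-dimethyl-9β-(2-oxoethyl)-5α,9α-decalin-4β,8α-dicarboxylate (C-12 aldehyde)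
Conditions: 1 M aq. HCl, THF, rt
Reagents that add atoms: water, O
Why: Acid-catalysed acetal hydrolysis should unmask the C-12 aldehyde, dilute aqueous acid leaving the tert-butyl esters intact.

Step 12
Reactants: 20 aldehyde; 21 3-(triphenyl-λ5-phosphanylidene)oxolan-2-one
Product: 22 (E)-α-alkylidene lactone (C-12=C-13 exocyclic to the oxolan-2-one ring; di-tert-butyl ester)
Conditions: toluene, 80 °C
Reagents that add atoms: none
Why: Wittig olefination of the aldehyde with the stabilised lactone ylide should form the C-12=C-13 bond as the E alkylidene lactone, whose geometry is lost in the next step.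

Step 13
Reactants: 22 alkylidene lactone
Product: 23 di-tert-butyl ester of the target (13-en-16,15-olide butenolide in place)
Conditions: RhCl3·3H2O (10 mol %), EtOH, 80 °C
Reagents that add atoms: none
Why: Rhodium hydride mediated alkene isomerisation (hydrometalation and β-hydride elimination) should move the exocyclic double bond into the ring to give the more stable endocyclic butenolide, with no stereocentre affected.

Step 14
Reactants: 23 di-tert-butyl ester
Product: 24 target diacid CNP0478950.1
Conditions: CF3CO2H/CH2Cl2 (1:3), 0 °C to rt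
Reagents that add atoms: none
Why: Acidolysis of both tert-butyl esters through the tert-butyl cation should free the two acids, including the hindered axial C-19 acid that would resist saponification, while the butenolide and all stereocentres are stable to the acid.

**Compound list**
1 | (R)-(−)-carvone | CC1=CC[C@H](CC1=O)C(C)=C | starting material
2 | tert-butyl methyl malonate | COC(=O)CC(=O)OC(C)(C)C | starting material
3 | Michael adduct (5β-malonyl, 7α-isopropenyl ring-B ketone) | CC1[C@H](C(C(=O)OC)C(=O)OC(C)(C)C)C[C@@H](C(C)=C)CC1=O | intermediate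
4 | malonic half-ester | CC1[C@H](C(C(=O)O)C(=O)OC(C)(C)C)C[C@@H](C(C)=C)CC1=O | intermediate
5 | acrylate ketone | CC1[C@H](C(=C)C(=O)OC(C)(C)C)C[C@@H](C(C)=C)CC1=O | intermediate
6 | C-9/C-10 trimethylsilyl enol ether | CC1=C(O[Si](C)(C)C)C[C@H](C(C)=C)C[C@H]1C(=C)C(=O)OC(C)(C)C | intermediate
7 | phenyl vinyl sulfone | C=CS(=O)(=O)c1ccccc1 | starting material
8 | tris(dimethylamino)sulfonium C-9/C-10 enolate | CC1=C([O-])C[C@H](C(C)=C)C[C@H]1C(=C)C(=O)OC(C)(C)C.CN(C)[S+](N(C)C)N(C)C | intermediate
9 | α-sulfonyl carbanion (C-10 Michael adduct) | C[C@]1(C[CH-]S(=O)(=O)c2ccccc2)[C@H](C(=C)C(=O)OC(C)(C)C)C[C@@H](C(C)=C)CC1=O.CN(C)[S+](N(C)C)N(C)C | intermediate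
10 | ring-A tert-butyl ester enolate | C[C@]12CC(S(=O)(=O)c3ccccc3)CC(=C([O-])OC(C)(C)C)[C@@H]1C[C@@H](C(C)=C)CC2=O.CN(C)[S+](N(C)C)N(C)C | intermediate
11 | 7α-isopropenyl trans-decalone (C-2 sulfone, 4β-ester) | C[C@]12CC(S(=O)(=O)c3ccccc3)C[C@](C)(C(=O)OC(C)(C)C)[C@@H]1C[C@@H](C(C)=C)CC2=O | intermediate
12 | α-methoxy hydroperoxide at the former isopropenyl carbon | C[C@]12CC(S(=O)(=O)c3ccccc3)C[C@](C)(C(=O)OC(C)(C)C)[C@@H]1C[C@@H](C(C)(OC)OO)CC2=O | intermediate
13 | trans-decalone (C-7 unsubstituted) | C[C@]12CC(S(=O)(=O)c3ccccc3)C[C@](C)(C(=O)OC(C)(C)C)[C@@H]1CCCC2=O | intermediate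
14 | C-8 tert-butyl β-keto ester | C[C@]12CC(S(=O)(=O)c3ccccc3)C[C@](C)(C(=O)OC(C)(C)C)[C@@H]1CCC(C(=O)OC(C)(C)C)C2=O | intermediate
15 | enol triflate | C[C@]12CC(S(=O)(=O)c3ccccc3)C[C@](C)(C(=O)OC(C)(C)C)[C@@H]1CCC(C(=O)OC(C)(C)C)=C2OS(=O)(=O)C(F)(F)F | intermediate
16 | (1,3-dioxolan-2-ylmethyl)zinc bromide | Br[Zn]CC1OCCO1 | starting material
17 | C-8=C-9 enoate with C-9 acetal side chain | C[C@]12CC(S(=O)(=O)c3ccccc3)C[C@](C)(C(=O)OC(C)(C)C)[C@@H]1CCC(C(=O)OC(C)(C)C)=C2CC1OCCO1 | intermediate
18 | kinetic C-8 epimer mixture of the saturated diester (9α-H) | C[C@]12CCC[C@](C)(C(=O)OC(C)(C)C)[C@@H]1CCC(C(=O)OC(C)(C)C)[C@@H]2CC1OCCO1 | intermediate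
19 | saturated diester acetal (8α-ester, 9β-side chain) | C[C@]12CCC[C@](C)(C(=O)OC(C)(C)C)[C@@H]1CC[C@@H](C(=O)OC(C)(C)C)[C@@H]2CC1OCCO1 | intermediate
20 | C-12 aldehyde | C[C@]12CCC[C@](C)(C(=O)OC(C)(C)C)[C@@H]1CC[C@@H](C(=O)OC(C)(C)C)[C@@H]2CC=O | intermediate
21 | 3-(triphenyl-λ5-phosphanylidene)oxolan-2-one | O=C1OCCC1=P(c1ccccc1)(c1ccccc1)c1ccccc1 | starting material
22 | (E)-α-alkylidene lactone | C[C@]12CCC[C@](C)(C(=O)OC(C)(C)C)[C@@H]1CC[C@@H](C(=O)OC(C)(C)C)[C@@H]2C/C=C1\CCOC1=O | intermediate
23 | di-tert-butyl ester of the target | C[C@]12CCC[C@](C)(C(=O)OC(C)(C)C)[C@@H]1CC[C@@H](C(=O)OC(C)(C)C)[C@@H]2CCC1=CCOC1=O | intermediate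
24 | CNP0478950.1 | C[C@]12CCC[C@](C)(C(=O)O)[C@@H]1CC[C@@H](C(=O)O)[C@@H]2CCC1=CCOC1=O | target

**Step count and risks**

Total step count: 14. Longest linear sequence: 14 steps from (R)-carvone (all other components are bought).

Steps most likely to fail:

1. Step 5. Proton transfer from C-8 of the regenerated ketone to the α-sulfonyl carbanion, or anionic oligomerisation of the vinyl sulfone, may outrun ring closure and stall the cascade at the open-chain adduct. The fallback sets out from 6 and comes back at 11; it cuts the cascade into stages and takes the ketone out of play. Fluoride-induced Michael addition of 6 to 7 with an immediate acetic acid quench should give the keto sulfone F1. Kinetic enolisation (LiN(iPr)2, Me3SiCl, THF, −78 °C; only C-8 carries α-hydrogen) then masks the ketone as the C-8/C-9 silyl enol ether F2. The sulfone is now the only acid left, so a further equivalent of LiN(iPr)2 should give the lithiated sulfone, which closes ring A on the acrylate. Addition of MeI and an acidic work-up, which also hydrolyses the enol ether, should return 11.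

2. Step 9. Transmetalation and reductive elimination at the tetrasubstituted carbon next to the quaternary C-10 may be slow, so that β-hydride elimination of the alkylpalladium species or reduction of the triflate takes over. The fallback sets out from 15 and comes back at 20; it uses a small allyl group as the masked acetaldehyde unit. Stille coupling of 15 with allyltributylstannane (Pd2(dba)3, AsPh3, LiCl, CuI, NMP, 60 °C) should give the allyl enoate F3. Reduction and equilibration as in step 10 (Li, NH3; then KOtBu) should give the 9β-allyl diester F4, and ozonolysis with a Me2S work-up should deliver aldehyde 20.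

3. Step 13. The double-bond migration may stop at an equilibrium mixture of exocyclic and endocyclic isomers, or be accompanied by partial loss of the tert-butyl esters in the hot acidic medium. The fallback sets out from 20 and comes back at 23; it builds the butenolide by sulfoxide elimination, which places the double bond in the ring. Reduction of 20 with NaBH4 should give the C-12 alcohol F5, and I2, PPh3 and imidazole should convert it into the iodide F6. 3-(Phenylsulfanyl)oxolan-2-one F7, made from 3-bromooxolan-2-one, thiophenol and Et3N, is deprotonated with LiN(iPr)2 (THF/DMPU) and alkylated with F6 to give the α-phenylsulfanyl lactone F8. Oxidation with mCPBA at −78 °C should give the sulfoxide F9, and thermal syn-elimination in toluene at 110 °C should give 23.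

**Further compounds**
F1 | step 5 | keto sulfone, tert-butyl 2-[2-methyl-3-oxo-2-(2-(phenylsulfonyl)ethyl)-5-(prop-1-en-2-yl)cyclohexyl]prop-2-enoate (10β-methyl, 5β-acrylate unit, 7α-isopropenyl) | C[C@]1(CCS(=O)(=O)c2ccccc2)[C@H](C(=C)C(=O)OC(C)(C)C)C[C@@H](C(C)=C)CC1=O
F2 | step 5 | C-8/C-9 trimethylsilyl enol ether of F1 | C[C@]1(CCS(=O)(=O)c2ccccc2)[C@H](C(=C)C(=O)OC(C)(C)C)C[C@@H](C(C)=C)C=C1O[Si](C)(C)C
F3 | step 9 | C-8=C-9 enoate with 9-allyl group | C[C@]12CC(S(=O)(=O)c3ccccc3)C[C@](C)(C(=O)OC(C)(C)C)[C@@H]1CCC(C(=O)OC(C)(C)C)=C2CC=C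
F4 | step 9 | 9β-allyl saturated diester (8α-ester, 9α-H) | C[C@]12CCC[C@](C)(C(=O)OC(C)(C)C)[C@@H]1CC[C@@H](C(=O)OC(C)(C)C)[C@@H]2CC=C
F5 | step 13 | C-12 alcohol | C[C@]12CCC[C@](C)(C(=O)OC(C)(C)C)[C@@H]1CC[C@@H](C(=O)OC(C)(C)C)[C@@H]2CCO
F6 | step 13 | C-12 iodide | C[C@]12CCC[C@](C)(C(=O)OC(C)(C)C)[C@@H]1CC[C@@H](C(=O)OC(C)(C)C)[C@@H]2CCI
F7 | step 13 | 3-(phenylsulfanyl)oxolan-2-one | O=C1OCCC1Sc1ccccc1
F8 | step 13 | α-phenylsulfanyl lactone (C-13 epimers) | C[C@]12CCC[C@](C)(C(=O)OC(C)(C)C)[C@@H]1CC[C@@H](C(=O)OC(C)(C)C)[C@@H]2CCC1(Sc3ccccc3)CCOC1=O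
F9 | step 13 | sulfoxide of F8 | C[C@]12CCC[C@](C)(C(=O)OC(C)(C)C)[C@@H]1CC[C@@H](C(=O)OC(C)(C)C)[C@@H]2CCC1(S(=O)c3ccccc3)CCOC1=O
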